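## Analysis of the target

The target is a flavan-3-ol whose C3 oxygen is acylated by (E)-ferulic acid. Ring A (benzo) carries hydroxyls at C5 and C7, ring C (pyran) holds O1, C2, C3 and C4, and ring B, a 3,5-dihydroxy-4-methoxyphenyl group, sits on C2. The two stereocentres, C2 and C3, are both R, so the C2 aryl group and the C3 acyloxy group are cis (the epi series, with the C3 substituent axial). Sensitive features are the five electron-rich phenols, the cinnamate double bond (which rules out a final hydrogenolysis), two aryl methyl ethers that must stay, and the C2–O1 bond, a benzylic aryl ether that can ionise under acid. The hard points are the cis-(2R,3R) relationship with absolute control, acylation of one aliphatic hydroxyl beside five phenols, and a deprotection that spares the alkene. The strategy rests on ring A: O1 is bound to C8a and C4 to the neighbouring C4a, and with oxygens at C5 and C7 these are the two carbons of a 3,5-dioxygenated benzyne. Ring C at the 2H-chromene level, with the C3 oxygen as an enol ether, is one hydrolysis away from a ketone whose C2 is epimerisable.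

## Retrosynthetic reasoning

**29 to 28.** The phenols are unmasked last. All five are carried as benzyl ethers, so that one Lewis-acid debenzylation with a cation scavenger frees them without hydrogen and leaves the cinnamate alkene of 29 alone.

**28 to 22 and 26.** The acyl–oxygen bond at C3 is cut. With every phenol benzylated, alcohol 22 has a single free hydroxyl, so the acylation needs no selectivity. Acid 26 is one condensation away from 23 and 24.

**22 to 21.** The C3–H bond is cut, leading back to racemic ketone 21. C2 of 21 is alpha to the carbonyl, benzylic and oxygen-substituted, hence readily enolised. A chiral transfer-hydrogenation catalyst can therefore funnel both enantiomers into one cis alcohol and set C2 and C3 together.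

**21 to 20.** The ketone is masked as the enol ether of 2H-chromene 20. An ethyl enol ether is chosen over a silyl one because the silyl group would not survive the fluoride that releases the aryne. Mild aqueous acid removes the ethyl group.

**20 to 8 and 16.** Three bonds are cut at once: O1–C8a, C4–C4a and O1–C2. Ring A becomes the aryne from 8, and C2, C3, C4, O1 and ring B come from enal 16. The forward reaction must add the aldehyde C=O across the aryne with the oxygen on the carbon remote from the flanking benzyloxy group, then open the four-membered ring and electrocyclise. The gain is convergence: two flat, achiral fragments give the whole benzopyran with the C3 oxygen in place.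

**8 to 1.** The silyl group and the triflate sit on adjacent carbons. The phenol oxygen of 1 is converted into a carbamate (2) that directs lithiation to the carbon it shares with a benzyloxy group. Silylation gives 6, and carbamate cleavage with triflation gives 8.

**16 to 12 and 13.** The C2=C3 alkene of the enal (flavan numbering) is cut by a Horner–Wadsworth–Emmons disconnection. Phosphonate 13 supplies C3, C4 and the enol oxygen, giving ester 14, and a reduction–oxidation pair (15, then 16) adjusts the oxidation level. Aldehyde 12 comes from commercial ester 9 by benzylation (10), reduction (11) and oxidation.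

## Alternatives that were turned down

Alternative 1: aryl etherification of an open-chain diol monoether. Disconnection: only the O1–C8a bond is cut, which leads to the open-chain bromide (1R,2R)-3-[2,4-bis(benzyloxy)-6-bromophenyl]-1-[3,5-bis(benzyloxy)-4-methoxyphenyl]-2-[(4-methoxybenzyl)oxy]propan-1-ol A1. Forward key step: a palladium-catalysed intramolecular C–O coupling (for example Pd(OAc)2, a bulky biaryl phosphine, Cs2CO3) in which the benzylic hydroxyl of A1 displaces the aryl bromide. It would give (2R,3R)-5,7-bis(benzyloxy)-2-[3,5-bis(benzyloxy)-4-methoxyphenyl]-3-[(4-methoxybenzyl)oxy]chroman A2 with retention, since no bond to a stereocentre is touched. For: both stereocentres of A1 would come from an asymmetric dihydroxylation of predictable sense, and the cis relationship of A2 is fixed before ring closure; on absolute stereocontrol this plan is stronger than the chosen one. Against: in A1 the bromide sits on a ring with two alkoxy donors and an ortho alkyl group, so oxidative addition and C–O reductive elimination are both slow. The secondary benzylic alkoxide on palladium has a beta hydrogen, so oxidation to a ketone with hydrodebromination competes. The two hydroxyls must be differentiated before A1 is reached, and the 4-methoxybenzyl group of A2 must later be removed oxidatively beside very electron-rich rings. Comparison: the sequence to A2 is linear and longer, whereas the chosen strategy makes three bonds in one convergent step with no hydroxyl differentiation and pays for this with a later dynamic resolution.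

Alternative 2: ortho-quinone methide cycloaddition with a Z-alkenylboronate. Disconnection: the C4–C3 and O1–C2 bonds are cut. The partners are 3,5-bis(benzyloxy)-2-(hydroxymethyl)phenol A3, the quinone methide precursor, and 2-{(Z)-2-[3,5-bis(benzyloxy)-4-methoxyphenyl]ethenyl}-4,4,5,5-tetramethyl-1,3,2-dioxaborolane A4. Forward key step: inverse-demand [4+2] cycloaddition of the quinone methide released from A3 with the Z alkene of A4. It would give (2S,3R)-5,7-bis(benzyloxy)-2-[3,5-bis(benzyloxy)-4-methoxyphenyl]-3-(4,4,5,5-tetramethyl-1,3,2-dioxaborolan-2-yl)chroman A5, with aryl and boron cis by suprafacial addition, and C–B oxidation of A5 with retention would follow. For: it is the shortest plan, the regiochemistry is electronically matched, and the cis relationship is set in the ring-forming step; on both step count and relative stereocontrol it beats the chosen route. Against: A5 is needed as one enantiomer, but a quinone methide with no substituent on its methylene carbon and an alkenylboronate such as A4 with no binding site give a chiral acid nothing to hold, so a resolution would be likely. Boron lowers the nucleophilicity of the alkene of A4, and its Z-styrene is twisted out of conjugation. The phloroglucinol-type quinone methide generated from A3 would be trapped readily by its own precursor. Comparison: the stereocentres of A5 are fixed irreversibly in the cycloaddition, whereas the chosen strategy keeps C2 labile and places absolute control in a step built for it.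

Alternative 3: ring-closing metathesis to a 3-alkoxy-2H-chromene. Disconnection: the C3=C4 bond is cut, which leads to the diene 1,5-bis(benzyloxy)-3-({(1R)-1-[3,5-bis(benzyloxy)-4-methoxyphenyl]-2-[(4-methoxybenzyl)oxy]prop-2-en-1-yl}oxy)-2-ethenylbenzene A6. Forward key step: ring closure of A6 with second-generation Grubbs catalyst to (2R)-5,7-bis(benzyloxy)-2-[3,5-bis(benzyloxy)-4-methoxyphenyl]-3-[(4-methoxybenzyl)oxy]-2H-chromene A7. For: the conditions are neutral, chromene formation by metathesis is well behaved in general, and A7 would carry C2 already resolved. Against: the ruthenium alkylidene forms a slowly turning-over alkoxycarbene with the enol ether of A6, and the ring A vinyl group is flanked by a benzyloxy group. C2 of A6 is a doubly activated benzylic ether carbon that would have to be made and kept enantiopure. Unmasking the C3 ketone of A7 would make that same centre enolisable, so the stereochemical investment would be lost. Comparison: A7 is the same type of intermediate as 20, reached in more steps and with a stereocentre that cannot be relied on, whereas the chosen strategy reaches this oxidation level convergently and treats C2 as labile on purpose.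

Key step: step 10

## Remarks on the chemistry (assumptions)

- Compounds 1, 9, 13, 23 and 24 are taken to be purchasable.
- The sense of induction in step 12 is assigned by letting the C2 flank of ketone 21 (aryl- and oxygen-bearing) take the place of the aryl group of an aryl alkyl ketone in the usual transition-state model. If the sense proved opposite, the mirror-image catalyst would be used with no other change.
- Racemic compounds 18, 20, 21 and F1 are drawn without configuration at the stereocentre.

## Route

Step 1
Reactants: 1 3,5-bis(benzyloxy)phenol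
Product: 2 3,5-bis(benzyloxy)phenyl N-isopropylcarbamate
Conditions: i-PrNCO, Et3N (cat.), CH2Cl2, rt
Reagents that add atoms: isopropyl isocyanate, CC(C)N=C=O
Why: Amine-catalysed addition of the phenol to the isocyanate (carbamoylation) installs a strong ortho-directing group that can later be removed under mild base.

Step 2
Reactants: 2 3,5-bis(benzyloxy)phenyl N-isopropylcarbamate
Product: 6 3,5-bis(benzyloxy)-2-(trimethylsilyl)phenyl N-isopropylcarbamate, via N-silyl carbamate 3 (not isolated), via aryllithium 4 (not isolated), via bis-silyl carbamate 5 (not isolated)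
Conditions: TMSOTf, TMEDA, Et2O, 0 °C to rt; n-BuLi, TMEDA, −78 °C; TMSCl, −78 °C to rt; aq. NaHSO4
Reagents that add atoms: chlorotrimethylsilane, C[Si](C)(C)Cl
Why: Directed ortho-metalation after in-situ N-silylation of the N–H; the carbamate directs lithiation to the ring carbon it shares with a benzyloxy group, the most activated site, and TMSCl traps the aryllithium at −78 °C before anionic Fries migration. The N-silyl group is lost on aqueous work-up.

Step 3
Reactants: 6 3,5-bis(benzyloxy)-2-(trimethylsilyl)phenyl N-isopropylcarbamate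
Product: 8 3,5-bis(benzyloxy)-2-(trimethylsilyl)phenyl trifluoromethanesulfonate, via silylphenol 7 (not isolated)
Conditions: Et2NH, DBU, MeCN, 40 °C; then PhNTf2, rt
Reagents that add atoms: N-phenylbis(trifluoromethanesulfonimide), O=S(=O)(N(c1ccccc1)S(=O)(=O)C(F)(F)F)C(F)(F)F
Why: Base-induced E1cB loss of isopropyl isocyanate (trapped by Et2NH as a urea) frees the phenoxide, which is triflated in the same flask. The conditions are mild enough to keep the aryl–silicon bond.

Step 4
Reactants: 9 methyl 3,5-dihydroxy-4-methoxybenzoate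
Product: 10 methyl 3,5-bis(benzyloxy)-4-methoxybenzoate
Conditions: BnBr, K2CO3, DMF, 60 °C
Reagents that add atoms: benzyl bromide, BrCc1ccccc1
Why: Williamson etherification of both phenols; the methyl ester is inert to carbonate in DMF.

Step 5
Reactants: 10 methyl 3,5-bis(benzyloxy)-4-methoxybenzoate
Product: 11 [3,5-bis(benzyloxy)-4-methoxyphenyl]methanol
Conditions: LiAlH4, THF, 0 °C to rt
Reagents that add atoms: none
Why: Hydride reduction of the ester to the benzylic alcohol; benzyl and methyl ethers are untouched.

Step 6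
Reactants: 11 [3,5-bis(benzyloxy)-4-methoxyphenyl]methanol
Product: 12 3,5-bis(benzyloxy)-4-methoxybenzaldehyde
Conditions: MnO2, CH2Cl2, rt
Reagents that add atoms: none
Why: Selective oxidation of a benzylic alcohol to the aldehyde without over-oxidation.

Step 7
Reactants: 12 3,5-bis(benzyloxy)-4-methoxybenzaldehyde; 13 ethyl 2-(diethoxyphosphoryl)-2-ethoxyacetate
Product: 14 ethyl (Z)-3-[3,5-bis(benzyloxy)-4-methoxyphenyl]-2-ethoxyprop-2-enoate
Conditions: NaH, THF, 0 °C to rt
Reagents that add atoms: none
Why: Horner–Wadsworth–Emmons olefination with an alpha-alkoxy phosphonoacetate; the Z isomer (aryl trans to the ester) is expected to predominate and is taken on after chromatography. The alkene geometry is in any case lost in step 10.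

Step 8
Reactants: 14 ethyl (Z)-3-[3,5-bis(benzyloxy)-4-methoxyphenyl]-2-ethoxyprop-2-enoate
Product: 15 (Z)-3-[3,5-bis(benzyloxy)-4-methoxyphenyl]-2-ethoxyprop-2-en-1-ol
Conditions: i-Bu2AlH, CH2Cl2, −78 °C; aq. KNaC4H4O6 (potassium sodium tartrate)
Reagents that add atoms: none
Why: 1,2-Reduction of the conjugated ester to the allylic alcohol; the neutral tartrate work-up protects the acid-labile enol ether.

Step 9
Reactants: 15 (Z)-3-[3,5-bis(benzyloxy)-4-methoxyphenyl]-2-ethoxyprop-2-en-1-ol
Product: 16 (Z)-3-[3,5-bis(benzyloxy)-4-methoxyphenyl]-2-ethoxyprop-2-enal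
Conditions: MnO2, CH2Cl2, rt
Reagents that add atoms: none
Why: Allylic oxidation under neutral conditions gives the enal without touching the enol ether.

Step 10
Reactants: 8 3,5-bis(benzyloxy)-2-(trimethylsilyl)phenyl trifluoromethanesulfonate; 16 (Z)-3-[3,5-bis(benzyloxy)-4-methoxyphenyl]-2-ethoxyprop-2-enal
Product: 20 rac-5,7-bis(benzyloxy)-2-[3,5-bis(benzyloxy)-4-methoxyphenyl]-3-ethoxy-2H-chromene, via aryne 17 (not isolated), via benzoxete 18 (not isolated), via ortho-quinone methide 19 (not isolated)
Conditions: CsF, MeCN, rt to 40 °C, slow addition of 8, Ar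
Reagents that add atoms: none
Why: Fluoride attacks the silyl group of 8 and expels triflate to give aryne 17; the carbonyl oxygen of 16 adds to the aryne carbon remote from the flanking benzyloxy group (the future C8a), and the resulting aryl anion, stabilised inductively by that group, closes on the oxocarbenium carbon in a stepwise formal [2+2] to give benzoxete 18. Strain then drives a 4π ring opening to ortho-quinone methide 19, and a thermal disrotatory oxa-6π electrocyclisation of its O=C8a–C4a=C4–C3=C2 unit forms O1–C2, closes ring C and restores the aromaticity of ring A. The closest known reaction type is the fluoride-induced reaction of arynes with alpha,beta-unsaturated aldehydes, which gives 2H-chromenes by this same sequence. Ring C is therefore closed by a pericyclic six-electron closure of a 1-oxatriene and not by an ionic cyclisation. C2 is the only new stereocentre; nothing in the achiral partners biases the closure, so 20 forms as the racemate, which is intended because C2 is set in step 12. The step needs regioselective aryne capture, secured by the distortion that the adjacent benzyloxy group imposes on the aryne (nucleophiles add meta to it), and reaction at C=O in preference to C=C, favoured because 16 has no enolisable hydrogen and its alkene is trisubstituted and hindered. The C5 benzyloxy group also turns the side chain of 19 towards the carbonyl oxygen, the geometry from which the electrocyclisation can occur. The enol oxygen is carried as an ethyl ether because a silyl enol ether would be cleaved by the fluoride.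

Step 11
Reactants: 20 rac-5,7-bis(benzyloxy)-2-[3,5-bis(benzyloxy)-4-methoxyphenyl]-3-ethoxy-2H-chromene
Product: 21 rac-5,7-bis(benzyloxy)-2-[3,5-bis(benzyloxy)-4-methoxyphenyl]chroman-3-one
Conditions: 1 M aq. HCl, THF, 0 °C to rt, degassed
Reagents that add atoms: water, O
Why: Acid-catalysed enol ether hydrolysis: protonation at C4 gives the C3 oxocarbenium ion, water adds and ethanol is lost. Aryl benzyl and methyl ethers are stable to dilute acid, and air is excluded because the ketone is oxidation-prone.

Step 12
Reactants: 21 rac-5,7-bis(benzyloxy)-2-[3,5-bis(benzyloxy)-4-methoxyphenyl]chroman-3-one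
Product: 22 (2R,3R)-5,7-bis(benzyloxy)-2-[3,5-bis(benzyloxy)-4-methoxyphenyl]chroman-3-ol
Conditions: RuCl[(R,R)-TsDPEN](p-cymene) (cat.), HCO2H, Et3N, DMF, 40 °C, Ar
Reagents that add atoms: none
Why: Noyori–Ikariya asymmetric transfer hydrogenation under dynamic kinetic resolution: C2 is alpha to the ketone, benzylic and oxygen-bearing, so amine-mediated enolisation should interconvert the ketone enantiomers faster than reduction. The catalyst reduces the (2R)-ketone from the face anti to the C2 aryl group, so hydride enters C3 trans to the aryl and the alcohol is cis; catalyst control sets 3R and, through the resolution, 2R.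

Step 13
Reactants: 23 4-(benzyloxy)-3-methoxybenzaldehyde; 24 malonic acid
Product: 26 (E)-3-[4-(benzyloxy)-3-methoxyphenyl]prop-2-enoic acid, via arylidenemalonic acid 25 (not isolated)
Conditions: pyridine, piperidine (cat.), 90 °C; aq. HCl
Reagents that add atoms: none
Why: Knoevenagel–Doebner condensation; decarboxylation of the arylidenemalonic acid gives the E-cinnamic acid, the thermodynamic isomer.

Step 14
Reactants: 22 (2R,3R)-5,7-bis(benzyloxy)-2-[3,5-bis(benzyloxy)-4-methoxyphenyl]chroman-3-ol; 26 (E)-3-[4-(benzyloxy)-3-methoxyphenyl]prop-2-enoic acid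
Product: 28 (2R,3R)-5,7-bis(benzyloxy)-2-[3,5-bis(benzyloxy)-4-methoxyphenyl]chroman-3-yl (E)-3-[4-(benzyloxy)-3-methoxyphenyl]prop-2-enoate, via acid chloride 27 (not isolated)
Conditions: 26, (COCl)2, DMF (cat.), CH2Cl2, 0 °C to rt, concentrate; then 22, Et3N, DMAP, CH2Cl2, 0 °C to rt
Reagents that add atoms: none
Why: DMAP-catalysed acylation of the hindered axial secondary alcohol by the acid chloride; the reaction occurs at oxygen, so C2 and C3 are untouched.

Step 15
Reactants: 28 (2R,3R)-5,7-bis(benzyloxy)-2-[3,5-bis(benzyloxy)-4-methoxyphenyl]chroman-3-yl (E)-3-[4-(benzyloxy)-3-methoxyphenyl]prop-2-enoate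
Product: 29 (2R,3R)-2-(3,5-dihydroxy-4-methoxyphenyl)-5,7-dihydroxychroman-3-yl (E)-3-(4-hydroxy-3-methoxyphenyl)prop-2-enoate
Conditions: BCl3, pentamethylbenzene, CH2Cl2, −78 °C; MeOH quench at −78 °C
Reagents that add atoms: none
Why: Lewis-acid debenzylation with a non-basic cation scavenger: BCl3 activates each aryl benzyl ether and the benzyl cation is transferred to pentamethylbenzene, which prevents C-benzylation of ring A. No hydrogen is used, so the alkene is spared, and at −78 °C the methyl ethers, the ester and the C2–O1 bond should survive.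

## Compound list

1 | 3,5-bis(benzyloxy)phenol | Oc1cc(OCc2ccccc2)cc(OCc2ccccc2)c1 | starting material
2 | 3,5-bis(benzyloxy)phenyl N-isopropylcarbamate | CC(C)NC(=O)Oc1cc(OCc2ccccc2)cc(OCc2ccccc2)c1 | intermediate
3 | 3,5-bis(benzyloxy)phenyl N-isopropyl-N-(trimethylsilyl)carbamate (not isolated) | CC(C)N([Si](C)(C)C)C(=O)Oc1cc(OCc2ccccc2)cc(OCc2ccccc2)c1 | intermediate
4 | 3,5-bis(benzyloxy)-2-lithiophenyl N-isopropyl-N-(trimethylsilyl)carbamate (not isolated) | CC(C)N([Si](C)(C)C)C(=O)Oc1cc(OCc2ccccc2)cc(OCc2ccccc2)c1[Li] | intermediate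
5 | 3,5-bis(benzyloxy)-2-(trimethylsilyl)phenyl N-isopropyl-N-(trimethylsilyl)carbamate (not isolated) | CC(C)N([Si](C)(C)C)C(=O)Oc1cc(OCc2ccccc2)cc(OCc2ccccc2)c1[Si](C)(C)C | intermediate
6 | 3,5-bis(benzyloxy)-2-(trimethylsilyl)phenyl N-isopropylcarbamate | CC(C)NC(=O)Oc1cc(OCc2ccccc2)cc(OCc2ccccc2)c1[Si](C)(C)C | intermediate
7 | 3,5-bis(benzyloxy)-2-(trimethylsilyl)phenol (as its phenoxide, not isolated) | Oc1cc(OCc2ccccc2)cc(OCc2ccccc2)c1[Si](C)(C)C | intermediate
8 | 3,5-bis(benzyloxy)-2-(trimethylsilyl)phenyl trifluoromethanesulfonate | C[Si](C)(C)c1c(OS(=O)(=O)C(F)(F)F)cc(OCc2ccccc2)cc1OCc1ccccc1 | intermediate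
9 | methyl 3,5-dihydroxy-4-methoxybenzoate | COC(=O)c1cc(O)c(OC)c(O)c1 | starting material
10 | methyl 3,5-bis(benzyloxy)-4-methoxybenzoate | COC(=O)c1cc(OCc2ccccc2)c(OC)c(OCc2ccccc2)c1 | intermediate
11 | [3,5-bis(benzyloxy)-4-methoxyphenyl]methanol | OCc1cc(OCc2ccccc2)c(OC)c(OCc2ccccc2)c1 | intermediate
12 | 3,5-bis(benzyloxy)-4-methoxybenzaldehyde | O=Cc1cc(OCc2ccccc2)c(OC)c(OCc2ccccc2)c1 | intermediate
13 | ethyl 2-(diethoxyphosphoryl)-2-ethoxyacetate | CCOC(=O)C(OCC)P(=O)(OCC)OCC | starting material
14 | ethyl (Z)-3-[3,5-bis(benzyloxy)-4-methoxyphenyl]-2-ethoxyprop-2-enoate | CCOC(=O)/C(=C/c1cc(OCc2ccccc2)c(OC)c(OCc2ccccc2)c1)OCC | intermediate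
15 | (Z)-3-[3,5-bis(benzyloxy)-4-methoxyphenyl]-2-ethoxyprop-2-en-1-ol | OC/C(=C/c1cc(OCc2ccccc2)c(OC)c(OCc2ccccc2)c1)OCC | intermediate
16 | (Z)-3-[3,5-bis(benzyloxy)-4-methoxyphenyl]-2-ethoxyprop-2-enal | O=C/C(=C/c1cc(OCc2ccccc2)c(OC)c(OCc2ccccc2)c1)OCC | intermediate
17 | 3,5-bis(benzyloxy)benzyne (not isolated) | C1#CC(OCc2ccccc2)=CC(OCc2ccccc2)=C1 | intermediate
18 | rac-3,5-bis(benzyloxy)-2-{(Z)-2-[3,5-bis(benzyloxy)-4-methoxyphenyl]-1-ethoxyethenyl}-2H-1-benzoxete (not isolated) | CCO/C(=C\c1cc(OCc2ccccc2)c(OC)c(OCc2ccccc2)c1)C1Oc2cc(OCc3ccccc3)cc(OCc3ccccc3)c21 | intermediate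
19 | (6Z)-3,5-bis(benzyloxy)-6-{(2Z)-3-[3,5-bis(benzyloxy)-4-methoxyphenyl]-2-ethoxyprop-2-en-1-ylidene}cyclohexa-2,4-dien-1-one (not isolated) | CCO/C(=C\c1cc(OCc2ccccc2)c(OC)c(OCc2ccccc2)c1)/C=C1\C(=O)C=C(OCc2ccccc2)C=C1OCc1ccccc1 | intermediate
20 | rac-5,7-bis(benzyloxy)-2-[3,5-bis(benzyloxy)-4-methoxyphenyl]-3-ethoxy-2H-chromene | CCOC1=Cc2c(OCc3ccccc3)cc(OCc3ccccc3)cc2OC1c1cc(OCc2ccccc2)c(OC)c(OCc2ccccc2)c1 | intermediate
21 | rac-5,7-bis(benzyloxy)-2-[3,5-bis(benzyloxy)-4-methoxyphenyl]chroman-3-one | O=C1Cc2c(OCc3ccccc3)cc(OCc3ccccc3)cc2OC1c1cc(OCc2ccccc2)c(OC)c(OCc2ccccc2)c1 | intermediate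
22 | (2R,3R)-5,7-bis(benzyloxy)-2-[3,5-bis(benzyloxy)-4-methoxyphenyl]chroman-3-ol | O[C@@H]1Cc2c(OCc3ccccc3)cc(OCc3ccccc3)cc2O[C@@H]1c1cc(OCc2ccccc2)c(OC)c(OCc2ccccc2)c1 | intermediate
23 | 4-(benzyloxy)-3-methoxybenzaldehyde | COc1cc(C=O)ccc1OCc1ccccc1 | starting material
24 | malonic acid | OC(=O)CC(=O)O | starting material
25 | 2-{[4-(benzyloxy)-3-methoxyphenyl]methylidene}propanedioic acid (not isolated) | COc1cc(C=C(C(=O)O)C(=O)O)ccc1OCc1ccccc1 | intermediate
26 | (E)-3-[4-(benzyloxy)-3-methoxyphenyl]prop-2-enoic acid | COc1cc(/C=C/C(=O)O)ccc1OCc1ccccc1 | intermediate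
27 | (E)-3-[4-(benzyloxy)-3-methoxyphenyl]prop-2-enoyl chloride (not isolated) | COc1cc(/C=C/C(=O)Cl)ccc1OCc1ccccc1 | intermediate
28 | (2R,3R)-5,7-bis(benzyloxy)-2-[3,5-bis(benzyloxy)-4-methoxyphenyl]chroman-3-yl (E)-3-[4-(benzyloxy)-3-methoxyphenyl]prop-2-enoate | COc1cc(/C=C/C(=O)O[C@@H]2Cc3c(OCc4ccccc4)cc(OCc4ccccc4)cc3O[C@@H]2c2cc(OCc3ccccc3)c(OC)c(OCc3ccccc3)c2)ccc1OCc1ccccc1 | intermediate
29 | 4'-O-methylepigallocatechin-3-O-ferulate, (2R,3R)-2-(3,5-dihydroxy-4-methoxyphenyl)-5,7-dihydroxychroman-3-yl (E)-3-(4-hydroxy-3-methoxyphenyl)prop-2-enoate | COc1cc(/C=C/C(=O)O[C@@H]2Cc3c(O)cc(O)cc3O[C@@H]2c2cc(O)c(OC)c(O)c2)ccc1O | target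

## Step count and risk

Total: 15 steps. Longest linear sequence: 11 steps (steps 4 to 12, then 14 and 15, from 9 to 29).

**Step 10 (key step).**
- Most likely to go wrong: capture of the aryne by the weakly nucleophilic aldehyde oxygen may be slower than aryne self-reaction, or than addition of the aryne to the electron-rich enol ether of the product or to the styrene unit of 16. A smaller risk is erosion of the regioselectivity of capture.
- Fallback: reach the same ortho-quinone methide without an aryne. Setting out from 1 and 16, condensation with PhB(OH)2 and AcOH in toluene at reflux should deliver the aldehyde to the ortho carbon of the phenol through rac-5,7-bis(benzyloxy)-4-{(Z)-2-[3,5-bis(benzyloxy)-4-methoxyphenyl]-1-ethoxyethenyl}-2-phenyl-4H-1,3,2-benzodioxaborinine F1. Its thermal fragmentation gives 19, which electrocyclises as before. Any hydrolysis of the enol ether under these conditions would only give 21, the next compound of the route. The fallback comes back to the route at 20.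

**Step 12.**
- Most likely to go wrong: enolisation at C2 may be too slow relative to reduction, giving a plain kinetic resolution with trans alcohol. Facial discrimination may be poor, because neither flank of the carbonyl is an aryl group directly, or the sense of induction may be reversed.
- Fallback: separate relative from absolute control. From 21, LiBH(s-Bu)3 in THF at −78 °C should attack anti to the C2 aryl group and give rac-cis-5,7-bis(benzyloxy)-2-[3,5-bis(benzyloxy)-4-methoxyphenyl]chroman-3-ol F2. Esterification with (S)-2-methoxy-2-phenylacetic acid (DCC, DMAP) gives two diastereomers: the (2R,3R)-chroman-3-yl (S)-2-methoxy-2-phenylacetate F3 and the (2S,3S)-chroman-3-yl (S)-2-methoxy-2-phenylacetate F4. These are separated by chromatography, and LiOH in THF/H2O cleaves F3. The fallback comes back at 22.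

**Step 15.**
- Most likely to go wrong: loss of the hindered 4'-methyl ether or of the guaiacol methyl ether by Lewis-acid demethylation, or ionisation of the benzylic C2–O1 bond with opening of ring C and capture of the cation by the scavenger.
- Fallback: change the protecting groups before acylation so that the end is a fluoride desilylation. From 22, hydrogenolysis (H2, Pd(OH)2/C, THF/MeOH) gives (2R,3R)-2-(3,5-dihydroxy-4-methoxyphenyl)chroman-3,5,7-triol F5. TBSCl and imidazole in DMF silylate the four phenols in preference to the hindered C3 hydroxyl and give (2R,3R)-5,7-bis[(tert-butyldimethylsilyl)oxy]-2-{3,5-bis[(tert-butyldimethylsilyl)oxy]-4-methoxyphenyl}chroman-3-ol F6. Commercial ferulic acid is silylated twice (TBSCl, imidazole) to tert-butyldimethylsilyl (E)-3-{4-[(tert-butyldimethylsilyl)oxy]-3-methoxyphenyl}prop-2-enoate F7, whose far more labile silyl ester is hydrolysed selectively with AcOH in THF/H2O to (E)-3-{4-[(tert-butyldimethylsilyl)oxy]-3-methoxyphenyl}prop-2-enoic acid F8. Coupling of F6 and F8 (DCC, DMAP) gives the pentasilylated ester, (2R,3R)-5,7-bis[(tert-butyldimethylsilyl)oxy]-2-{3,5-bis[(tert-butyldimethylsilyl)oxy]-4-methoxyphenyl}chroman-3-yl (E)-3-{4-[(tert-butyldimethylsilyl)oxy]-3-methoxyphenyl}prop-2-enoate F9. HF·pyridine in THF/pyridine removes the silyl groups. The fallback comes back at 29.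

**Step 2.**
- Most likely to go wrong: deprotonation of a benzylic OCH2 group followed by Wittig rearrangement, lithiation at the carbon between the two benzyloxy groups, or migration of the carbamoyl group to carbon on warming.
- Fallback: place the silyl group by halogen–lithium exchange and oxygen-to-carbon silyl migration instead of directed metalation. From 1, amine-catalysed ortho-bromination (NBS, i-Pr2NH cat., CH2Cl2) gives 3,5-bis(benzyloxy)-2-bromophenol F10. HMDS gives [3,5-bis(benzyloxy)-2-bromophenoxy]trimethylsilane F11. Treatment with n-BuLi in THF at −100 °C exchanges bromine for lithium and the silyl group migrates to carbon, giving the lithium phenoxide of 7, which Tf2O converts to the triflate. The fallback comes back at 8.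

## Further compounds

F1 | step 10 | rac-5,7-bis(benzyloxy)-4-{(Z)-2-[3,5-bis(benzyloxy)-4-methoxyphenyl]-1-ethoxyethenyl}-2-phenyl-4H-1,3,2-benzodioxaborinine | CCO/C(=C\c1cc(OCc2ccccc2)c(OC)c(OCc2ccccc2)c1)C1OB(c2ccccc2)Oc2cc(OCc3ccccc3)cc(OCc3ccccc3)c21
F2 | step 12 | rac-cis-5,7-bis(benzyloxy)-2-[3,5-bis(benzyloxy)-4-methoxyphenyl]chroman-3-ol (both enantiomers) | O[C@@H]1Cc2c(OCc3ccccc3)cc(OCc3ccccc3)cc2O[C@@H]1c1cc(OCc2ccccc2)c(OC)c(OCc2ccccc2)c1.O[C@H]1Cc2c(OCc3ccccc3)cc(OCc3ccccc3)cc2O[C@H]1c1cc(OCc2ccccc2)c(OC)c(OCc2ccccc2)c1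
F3 | step 12 | (2R,3R)-5,7-bis(benzyloxy)-2-[3,5-bis(benzyloxy)-4-methoxyphenyl]chroman-3-yl (S)-2-methoxy-2-phenylacetate | CO[C@H](C(=O)O[C@@H]1Cc2c(OCc3ccccc3)cc(OCc3ccccc3)cc2O[C@@H]1c1cc(OCc2ccccc2)c(OC)c(OCc2ccccc2)c1)c1ccccc1
F4 | step 12 | (2S,3S)-5,7-bis(benzyloxy)-2-[3,5-bis(benzyloxy)-4-methoxyphenyl]chroman-3-yl (S)-2-methoxy-2-phenylacetate | CO[C@H](C(=O)O[C@H]1Cc2c(OCc3ccccc3)cc(OCc3ccccc3)cc2O[C@H]1c1cc(OCc2ccccc2)c(OC)c(OCc2ccccc2)c1)c1ccccc1
F5 | step 15 | (2R,3R)-2-(3,5-dihydroxy-4-methoxyphenyl)chroman-3,5,7-triol | O[C@@H]1Cc2c(O)cc(O)cc2O[C@@H]1c1cc(O)c(OC)c(O)c1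
F6 | step 15 | (2R,3R)-5,7-bis[(tert-butyldimethylsilyl)oxy]-2-{3,5-bis[(tert-butyldimethylsilyl)oxy]-4-methoxyphenyl}chroman-3-ol | O[C@@H]1Cc2c(O[Si](C)(C)C(C)(C)C)cc(O[Si](C)(C)C(C)(C)C)cc2O[C@@H]1c1cc(O[Si](C)(C)C(C)(C)C)c(OC)c(O[Si](C)(C)C(C)(C)C)c1
F7 | step 15 | tert-butyldimethylsilyl (E)-3-{4-[(tert-butyldimethylsilyl)oxy]-3-methoxyphenyl}prop-2-enoate | COc1cc(/C=C/C(=O)O[Si](C)(C)C(C)(C)C)ccc1O[Si](C)(C)C(C)(C)C
F8 | step 15 | (E)-3-{4-[(tert-butyldimethylsilyl)oxy]-3-methoxyphenyl}prop-2-enoic acid | COc1cc(/C=C/C(=O)O)ccc1O[Si](C)(C)C(C)(C)C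
F9 | step 15 | (2R,3R)-5,7-bis[(tert-butyldimethylsilyl)oxy]-2-{3,5-bis[(tert-butyldimethylsilyl)oxy]-4-methoxyphenyl}chroman-3-yl (E)-3-{4-[(tert-butyldimethylsilyl)oxy]-3-methoxyphenyl}prop-2-enoate | COc1cc(/C=C/C(=O)O[C@@H]2Cc3c(O[Si](C)(C)C(C)(C)C)cc(O[Si](C)(C)C(C)(C)C)cc3O[C@@H]2c2cc(O[Si](C)(C)C(C)(C)C)c(OC)c(O[Si](C)(C)C(C)(C)C)c2)ccc1O[Si](C)(C)C(C)(C)C
F10 | step 2 | 3,5-bis(benzyloxy)-2-bromophenol | Oc1cc(OCc2ccccc2)cc(OCc2ccccc2)c1Br
F11 | step 2 | [3,5-bis(benzyloxy)-2-bromophenoxy]trimethylsilane | C[Si](C)(C)Oc1cc(OCc2ccccc2)cc(OCc2ccccc2)c1Br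
A1 | alternative 1 | (1R,2R)-3-[2,4-bis(benzyloxy)-6-bromophenyl]-1-[3,5-bis(benzyloxy)-4-methoxyphenyl]-2-[(4-methoxybenzyl)oxy]propan-1-ol | COc1ccc(CO[C@H](Cc2c(OCc3ccccc3)cc(OCc3ccccc3)cc2Br)[C@H](O)c2cc(OCc3ccccc3)c(OC)c(OCc3ccccc3)c2)cc1
A2 | alternative 1 | (2R,3R)-5,7-bis(benzyloxy)-2-[3,5-bis(benzyloxy)-4-methoxyphenyl]-3-[(4-methoxybenzyl)oxy]chroman | COc1ccc(CO[C@@H]2Cc3c(OCc4ccccc4)cc(OCc4ccccc4)cc3O[C@@H]2c2cc(OCc3ccccc3)c(OC)c(OCc3ccccc3)c2)cc1
A3 | alternative 2 | 3,5-bis(benzyloxy)-2-(hydroxymethyl)phenol | OCc1c(O)cc(OCc2ccccc2)cc1OCc1ccccc1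
A4 | alternative 2 | 2-{(Z)-2-[3,5-bis(benzyloxy)-4-methoxyphenyl]ethenyl}-4,4,5,5-tetramethyl-1,3,2-dioxaborolane | CC1(C)OB(/C=C\c2cc(OCc3ccccc3)c(OC)c(OCc3ccccc3)c2)OC1(C)C
A5 | alternative 2 | (2S,3R)-5,7-bis(benzyloxy)-2-[3,5-bis(benzyloxy)-4-methoxyphenyl]-3-(4,4,5,5-tetramethyl-1,3,2-dioxaborolan-2-yl)chroman | CC1(C)OB(OC1(C)C)[C@@H]1Cc2c(OCc3ccccc3)cc(OCc3ccccc3)cc2O[C@@H]1c1cc(OCc2ccccc2)c(OC)c(OCc2ccccc2)c1
A6 | alternative 3 | 1,5-bis(benzyloxy)-3-({(1R)-1-[3,5-bis(benzyloxy)-4-methoxyphenyl]-2-[(4-methoxybenzyl)oxy]prop-2-en-1-yl}oxy)-2-ethenylbenzene | COc1ccc(COC(=C)[C@H](Oc2cc(OCc3ccccc3)cc(OCc3ccccc3)c2C=C)c2cc(OCc3ccccc3)c(OC)c(OCc3ccccc3)c2)cc1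
A7 | alternative 3 | (2R)-5,7-bis(benzyloxy)-2-[3,5-bis(benzyloxy)-4-methoxyphenyl]-3-[(4-methoxybenzyl)oxy]-2H-chromene | COc1ccc(COC2=Cc3c(OCc4ccccc4)cc(OCc4ccccc4)cc3O[C@@H]2c2cc(OCc3ccccc3)c(OC)c(OCc3ccccc3)c2)cc1
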